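**Retrosynthetic overview**
1. Bulbocodin D (9) ⇐ global hydrogenolysis of its tris-O-benzyl ether 8.
2. 8 ⇐ both ArCH2–Ar′ units cut into three pieces each: an ortho C–H of phenol 5, formaldehyde as the CH2 linchpin, and 4-(benzyloxy)phenylboronic acid (new boron-templated double ortho-arylmethylation, one pot).
3. 5 (3′-O-benzylbatatasin III) ⇐ B-alkyl Suzuki coupling of 3-bromo-5-methoxyphenol with the 9-BBN adduct of 3-benzyloxystyrene; the styrene ⇐ Wittig methylenation of 3-benzyloxybenzaldehyde.
4. No ring is formed: all four benzene rings are bought. Order of attachment: B ring to A ring (bibenzyl), then the two p-oxybenzyl rings to the A ring, then deprotection.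

Assumption: the target SMILES has no stereocentre or stereoaxis (the molecule is achiral), so "single enantiomer" is taken to mean the single constitutional isomer drawn; no stereocontrol is needed.

**Step 1**
Reactants: 1, 3-(benzyloxy)benzaldehyde; 2, methyltriphenylphosphonium bromide
Product: 3, 1-(benzyloxy)-3-vinylbenzene (3-benzyloxystyrene)
Conditions: Ph3PCH3Br (1.3 equiv), KOtBu (1.3 equiv), THF, 0 °C → rt
Reagents that add atoms: methyltriphenylphosphonium bromide (2), C[P+](c1ccccc1)(c1ccccc1)c1ccccc1.[Br-] (supplies the =CH2 carbon)
Why: Wittig methylenation of a non-enolisable aryl aldehyde with the unstabilised ylide; the aryl benzyl ether is inert to base.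

**Step 2**
Reactants: 3, 1-(benzyloxy)-3-vinylbenzene; 4, 3-bromo-5-methoxyphenol
Product: 5, 3-{2-[3-(benzyloxy)phenyl]ethyl}-5-methoxyphenol (3′-O-benzylbatatasin III)
Conditions: 9-BBN (1.3 equiv), THF, 0 °C → rt; then 4 (0.8 equiv), Pd(dppf)Cl2 (5 mol %), aq K3PO4 (4 equiv), THF/DMF, 65 °C
Reagents that add atoms: none (9-BBN delivers only H)
Why: Anti-Markovnikov hydroboration of the styrene followed by B-alkyl Suzuki–Miyaura coupling forms the sp3–sp2 bond of the bibenzyl without hydrogenation, so the benzyl ether survives; the free phenol is tolerated as its phenoxide with excess base.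

**Step 3**
Reactants: 5, 3-{2-[3-(benzyloxy)phenyl]ethyl}-5-methoxyphenol; 6, 4-(benzyloxy)phenylboronic acid; 7, paraformaldehyde
Product: 8, 2,6-bis[4-(benzyloxy)benzyl]-3-{2-[3-(benzyloxy)phenyl]ethyl}-5-methoxyphenol
Conditions: 6 (3.0 equiv), (CH2O)n (6 equiv, two portions), EtCO2H (0.5 equiv), PhMe (0.05 M), Dean–Stark, 80 → 110 °C; mono-adducts resubjected if present
Reagents that add atoms: 4-(benzyloxy)phenylboronic acid (6), OB(O)c1ccc(OCc2ccccc2)cc1 (two aryl groups); paraformaldehyde (7), C=O (two CH2 carbons)
Why: Proposed new method: a boron-templated three-component ortho-arylmethylation (Nagata–Petasis cascade) run twice in one pot. Phenol, CH2O and ArB(OH)2 condense with loss of water to a 2-aryl-4H-1,3,2-benzodioxaborin, which fixes the new C–C bond ortho to the OH through a six-membered boron-bound transition state, so the position para to OH and the O-benzylated B ring cannot react. Carboxylic-acid-assisted heterolysis of the benzylic C–O(B) bond, easy here because the ring carries OH and OMe ortho/para to that carbon, gives an o-quinone methide still bound to boron through oxygen. Carboxylate re-coordination then makes a tetracoordinate boronate, and the electron-rich 4-benzyloxyphenyl group migrates ipso from B to the exocyclic CH2 through a six-membered cyclic transition state. The released phenol borate exchanges onto fresh boronic acid and the cycle repeats at the second ortho position, with B(OH)3 as the by-product. The closest known reaction types are Nagata ortho-hydroxyalkylation of phenols via benzodioxaborins, where the B-aryl group is only a spectator, and Petasis-type aryl transfer from boronates to o-quinone methides. Their merger with formaldehyde as a CH2 linchpin, transfer of the boron aryl group, and twofold operation on both sides of one phenol have not been demonstrated.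

**Step 4**
Reactants: 8, 2,6-bis[4-(benzyloxy)benzyl]-3-{2-[3-(benzyloxy)phenyl]ethyl}-5-methoxyphenol
Product: 9, bulbocodin D, 2,6-bis(4-hydroxybenzyl)-3-[2-(3-hydroxyphenyl)ethyl]-5-methoxyphenol (achiral)
Conditions: H2 (1 atm), 10% Pd/C, EtOAc/MeOH, rt
Reagents that add atoms: none
Why: Catalytic hydrogenolysis cleaves the three aryl benzyl ethers (O–CH2Ph) while the diarylmethane and bibenzyl C–C bonds, the aryl methyl ether and the arenes are inert under these mild conditions.

**Compound list**
1 | 3-(benzyloxy)benzaldehyde | O=Cc1cccc(OCc2ccccc2)c1 | starting material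
2 | methyltriphenylphosphonium bromide | C[P+](c1ccccc1)(c1ccccc1)c1ccccc1.[Br-] | starting material
3 | 1-(benzyloxy)-3-vinylbenzene | C=Cc1cccc(OCc2ccccc2)c1 | intermediate
4 | 3-bromo-5-methoxyphenol | COc1cc(O)cc(Br)c1 | starting material
5 | 3-{2-[3-(benzyloxy)phenyl]ethyl}-5-methoxyphenol | COc1cc(O)cc(CCc2cccc(OCc3ccccc3)c2)c1 | intermediate
6 | 4-(benzyloxy)phenylboronic acid | OB(O)c1ccc(OCc2ccccc2)cc1 | starting material
7 | paraformaldehyde (formaldehyde equivalent) | C=O | starting material
8 | 2,6-bis[4-(benzyloxy)benzyl]-3-{2-[3-(benzyloxy)phenyl]ethyl}-5-methoxyphenol | COc1cc(CCc2cccc(OCc3ccccc3)c2)c(Cc2ccc(OCc3ccccc3)cc2)c(O)c1Cc1ccc(OCc2ccccc2)cc1 | intermediate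
9 | bulbocodin D, 2,6-bis(4-hydroxybenzyl)-3-[2-(3-hydroxyphenyl)ethyl]-5-methoxyphenol | COc1cc(CCc2cccc(O)c2)c(Cc2ccc(O)cc2)c(O)c1Cc1ccc(O)cc1 | target

**Total step count:** 4
**Longest linear sequence:** 4 steps (from 3-(benzyloxy)benzaldehyde)

**Three steps most likely to fail**
1. Step 3 (proposed new step). Risks: the o-quinone methide is intercepted before aryl transfer (methylene-bridged dimers, or 7-membered intramolecular Friedel–Crafts closure onto the B ring), the second cycle stalls, or the boronic acid protodeboronates. Fallback with known chemistry: stepwise ortho-specific benzylation. Condense 5 with 4-(benzyloxy)benzaldehyde and PhB(OH)2 (cat. EtCO2H, PhMe, Dean–Stark) to the 4-aryl-2-phenyl-4H-1,3,2-benzodioxaborin, cleave it by ionic hydrogenation (Et3SiH, TFA, CH2Cl2, 0 °C) to the ortho-(4-benzyloxybenzyl)phenol, and repeat on the second ortho position. This gives the same compound 8 in four steps instead of one, with the benzylic carbon coming from the aldehyde and the hydrogen from the silane.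
2. Step 2. Risks: slow oxidative addition or protodeboronation with the electron-rich free bromophenol. Fallback: build the C2 bridge by olefination instead. Wittig reaction of 3-hydroxy-5-methoxybenzaldehyde with (3-benzyloxybenzyl)triphenylphosphonium bromide (excess KOtBu) gives the stilbene, and diimide reduction (TsNHNH2, NaOAc, THF/H2O, reflux) saturates the alkene without touching the benzyl ether, giving 5.
3. Step 4. Risks: incomplete removal of three benzyl ethers, or air oxidation of the electron-rich tetraphenol during prolonged hydrogenolysis. Fallback: change the protecting-group plan to silyl ethers. Carry the B-ring phenol as a TIPS ether and use 4-(tert-butyldimethylsilyloxy)phenylboronic acid in Step 3, then finish with one fluoride deprotection (TBAF/AcOH, THF, 0 °C) instead of hydrogenolysis.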